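Ring numbering used below: C1 = the CH2OH-bearing carbon, C4=C5 the Z alkene, C8=C9 the E alkene, C12 = the ring carbon that carries the dienyl side chain.
- Retrosynthetic cuts: the exocyclic C12–C(=CH2) bond (Zweifel coupling), the ring bond C2–C3 (sulfone/allylic bromide macrocyclisation), the ring bond C11–C12 (lithiation–borylation), and C10–C11 (borylmethylation).
- Forward order: nerol supplies C3–C10 with the 4Z alkene, SeO2 sets the 8E alkene, and C11 is added as CH2Bpin. An Evans-derived piece supplies C1, C2 and C12–C14. Lithiation–borylation joins the two, the side chain (a 2-bromo-1-alkene made by bromoboration of an enyne) is attached at C12, and the 14-membered ring closes last, followed by desulfonylation and desilylation.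
- Stereochemistry: C1 comes from an Evans alkylation on (S)-4-benzyloxazolidinone. C12 comes from (+)-sparteine-controlled lithiation–borylation (a C–B stereocentre) and is transferred with retention in the key step.
- Enabling feature: C12 is a ring CH flanked by two ring CH2 groups (C11, C13) and bonded to the internal carbon of an exocyclic C=CH2. This sec-alkyl–C(=CH2)R junction is what results when a secondary alkyl boronic ester and an α-substituted vinyllithium, two nucleophilic carbons, are joined oxidatively by iodine.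

Key step: step 14

Remark: the sulfonyl-bearing ring carbon (C2) of 35 and the boron-bearing carbon of 29 arise as epimer mixtures that the following operation erases, so they are drawn without configuration. (+)-Sparteine and B-bromo-9-BBN are taken as purchasable reagents.

Route

Step 1
Reactants: 1 5-bromo-2-methylpent-2-ene (homoprenyl bromide); 2 lithium acetylide–ethylenediamine complex
Product: 3 6-methylhept-5-en-1-yne
Conditions: DMSO, 10 °C → rt
Reagents that add atoms: none
Why: SN2 alkylation of an alkali acetylide in DMSO by the unbranched primary homoallylic bromide should give the terminal enyne, substitution outrunning E2 at this unhindered carbon.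

Step 2
Reactants: 3 6-methylhept-5-en-1-yne
Product: 5 2-bromo-6-methylhepta-1,5-diene, via (Z)-2-bromoalkenyl-9-BBN adduct 4 (not isolated)
Conditions: B-Br-9-BBN, CH2Cl2, 0 °C; then AcOH, 0 °C → rt
Reagents that add atoms: B-bromo-9-borabicyclo[3.3.1]nonane BrB1C2CCCC1CCC2
Why: Bromoboration of a terminal alkyne with B-bromo-9-BBN is a syn, Markovnikov addition (bromine to the internal carbon, adduct 4) that leaves alkenes alone, and protonolysis of the alkenyl C–B bond by acetic acid with retention should give the 2-bromo-1-alkene.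

Step 3
Reactants: 6 nerol [(2Z)-3,7-dimethylocta-2,6-dien-1-ol]
Product: 7 tert-butyl{[(2Z)-3,7-dimethylocta-2,6-dien-1-yl]oxy}dimethylsilane
Conditions: TBSCl, imidazole, DMF, rt
Reagents that add atoms: tert-butyldimethylsilyl chloride CC(C)(C)[Si](C)(C)Cl
Why: Standard silylation of a primary allylic alcohol that leaves the Z alkene untouched.

Step 4
Reactants: 7 neryl TBS ether
Product: 8 (2E,6Z)-8-[(tert-butyldimethylsilyl)oxy]-2,6-dimethylocta-2,6-dien-1-ol
Conditions: SeO2 (cat.), t-BuOOH, salicylic acid (cat.), CH2Cl2, 0 °C → rt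
Reagents that add atoms: tert-butyl hydroperoxide CC(C)(C)OO
Why: Sharpless catalytic SeO2 allylic oxidation (ene reaction then [2,3]-shift) should hydroxylate the E-methyl group of the electron-richer distal alkene with E geometry, the 2,3-alkene being deactivated by the allylic silyloxy group.

Step 5
Reactants: 8 (2E,6Z)-allylic alcohol
Product: 9 {[(2Z,6E)-8-bromo-3,7-dimethylocta-2,6-dien-1-yl]oxy}(tert-butyl)dimethylsilane
Conditions: CBr4, PPh3, CH2Cl2, 0 °C
Reagents that add atoms: carbon tetrabromide BrC(Br)(Br)Br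
Why: Appel bromination of a primary allylic alcohol proceeds by SN2 displacement of the oxyphosphonium ion at low temperature and should keep both alkene geometries.

Step 6
Reactants: 9 allylic bromide; 10 bis(4,4,5,5-tetramethyl-1,3,2-dioxaborolan-2-yl)methane
Product: 12 tert-butyl{[(2Z,6E)-3,7-dimethyl-9-(4,4,5,5-tetramethyl-1,3,2-dioxaborolan-2-yl)nona-2,6-dien-1-yl]oxy}dimethylsilane, via (pinacolboryl)methylsodium 11 (not isolated)
Conditions: NaOt-Bu, THF, rt
Reagents that add atoms: none
Why: Deborylative alkylation of a geminal bis(boronate): tert-butoxide activates one boron of 10 to release the α-boryl carbanion 11, which should displace the primary allylic bromide by SN2 and so add the CH2Bpin unit (ring C11).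

Step 7
Reactants: 13 (S)-4-benzyl-1,3-oxazolidin-2-one; 14 pent-4-enoyl chloride
Product: 15 (S)-4-benzyl-3-(pent-4-enoyl)-1,3-oxazolidin-2-one
Conditions: Et3N, DMAP (cat.), CH2Cl2, 0 °C → rt
Reagents that add atoms: none
Why: DMAP-catalysed N-acylation of the oxazolidinone with an acid chloride is a standard entry to Evans imides.

Step 8
Reactants: 15 N-pentenoyl oxazolidinone; 16 chloromethyl phenyl sulfide
Product: 18 (4S)-4-benzyl-3-{(2S)-2-[(phenylsulfanyl)methyl]pent-4-enoyl}-1,3-oxazolidin-2-one, via trichlorotitanium Z-enolate 17 (not isolated)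
Conditions: TiCl4, i-Pr2NEt, CH2Cl2, 0 °C; then 16, 0 °C → rt
Reagents that add atoms: none
Why: Evans titanium-enolate alkylation: the chelated Z-enolate 17 is shielded on one face by the benzyl group, so the thionium-type electrophile from 16 should add to the opposite face and set the α-centre (future ring C1) as 2S.

Step 9
Reactants: 18 alkylated imide
Product: 19 (2S)-2-[(phenylsulfanyl)methyl]pent-4-en-1-ol
Conditions: LiBH4, MeOH (1 equiv), THF, 0 °C
Reagents that add atoms: none
Why: Reductive cleavage of the imide with LiBH4 should give the primary alcohol without epimerisation and return the auxiliary, the sulfide and alkene being inert to borohydride.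

Step 10
Reactants: 19 (2S)-alcohol
Product: 20 triisopropyl{[(2S)-2-[(phenylsulfanyl)methyl]pent-4-en-1-yl]oxy}silane
Conditions: TIPSCl, imidazole, DMF, rt
Reagents that add atoms: triisopropylsilyl chloride CC(C)[Si](Cl)(C(C)C)C(C)C
Why: Silylation of the primary alcohol with a bulky silyl group chosen to survive s-BuLi, iodine, mild acid and LDA in the later steps.

Step 11
Reactants: 20 TIPS ether
Product: 22 (4S)-4-[(phenylsulfanyl)methyl]-5-[(triisopropylsilyl)oxy]pentan-1-ol, via B-alkyl-9-BBN adduct 21 (not isolated)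
Conditions: 9-BBN, THF, 0 °C → rt; then NaOH, H2O2, 0 °C
Reagents that add atoms: hydrogen peroxide OO
Why: Anti-Markovnikov hydroboration of the terminal alkene with 9-BBN and alkaline peroxide oxidation of 21 at 0 °C should give the primary alcohol, the aryl sulfide being slow to oxidise under basic peroxide.

Step 12
Reactants: 22 primary alcohol
Product: 23 (4S)-4-[(phenylsulfanyl)methyl]-5-[(triisopropylsilyl)oxy]pentyl 2,4,6-triisopropylbenzoate
Conditions: 2,4,6-triisopropylbenzoic acid, PPh3, DIAD, THF, 0 °C → rt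
Reagents that add atoms: 2,4,6-triisopropylbenzoic acid CC(C)c1cc(C(C)C)c(C(=O)O)c(C(C)C)c1
Why: Mitsunobu esterification of a primary alcohol with the hindered benzoic acid installs the directing and leaving group for lithiation–borylation.

Step 13
Reactants: 23 triisopropylbenzoate; 12 homoallylic pinacol boronic ester
Product: 26 (2Z,6E,10S,13S)-1-(tert-butyldimethylsilyloxy)-3,7-dimethyl-13-(phenylsulfanylmethyl)-10-(4,4,5,5-tetramethyl-1,3,2-dioxaborolan-2-yl)-14-(triisopropylsilyloxy)tetradeca-2,6-diene, via (1R)-1-lithio benzoate 24 (not isolated), via lithium boronate complex 25 (not isolated)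
Conditions: s-BuLi, (+)-sparteine, Et2O, −78 °C; then 12, −78 °C; then 35 °C
Reagents that add atoms: none
Why: Hoppe–Aggarwal lithiation–borylation: (+)-sparteine-controlled deprotonation gives the configurationally stable (R)-lithio benzoate 24, boronic ester 12 is captured with retention to give ate complex 25, and the 1,2-shift of the homoallyl group anti to the departing benzoate (inversion) should set the C–B stereocentre as S under reagent control.

Step 14
Reactants: 26 secondary pinacol boronic ester; 5 2-bromo-6-methylhepta-1,5-diene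
Product: 30 (2Z,6E,10S,13S)-1-(tert-butyldimethylsilyloxy)-3,7-dimethyl-10-(6-methylhepta-1,5-dien-2-yl)-13-(phenylsulfanylmethyl)-14-(triisopropylsilyloxy)tetradeca-2,6-diene, via (6-methylhepta-1,5-dien-2-yl)lithium 27 (not isolated), via lithium alkenylboronate complex 28 (not isolated), via β-iodoalkyl boronic ester 29 (not isolated)
Conditions: 5, t-BuLi (2 equiv), Et2O–THF, −78 °C; 26, −78 °C; I2, MeOH–THF, −78 °C; NaOMe, MeOH, −78 °C → rt
Reagents that add atoms: none
Why: Zweifel olefination: bromine–lithium exchange on 5 gives vinyllithium 27, which adds to boron of 26 to give ate complex 28, iodine attacks the CH2 terminus of the electron-rich alkenyl group and triggers a 1,2-shift of the secondary alkyl group from boron to the adjacent carbon (29), and methoxide-induced anti β-elimination of iodide and B(pin) releases the 1,1-disubstituted alkene. The closest known reaction type is the transition-metal-free coupling of enantioenriched secondary pinacol boronic esters with α-substituted vinyllithiums, formally an oxidative union of two nucleophilic carbons. No ring is closed in this step. No new stereocentre is created: the C–B stereocentre from step 13 becomes the carbon stereocentre C10 (ring C12) with retention, because the migrating carbon keeps its configuration in the 1,2-metallate shift. The step needs iodination of the boronate-bound alkene in preference to the two trisubstituted alkenes and the aryl sulfide, which the anionic ate complex should secure as by far the most electron-rich π system at −78 °C with near-stoichiometric iodine, and it needs migration of carbon and not of a pinacol oxygen, which is the normal course for secondary alkyl groups.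

Step 15
Reactants: 30 sulfide
Product: 31 (2Z,6E,10S,13S)-1-(tert-butyldimethylsilyloxy)-3,7-dimethyl-10-(6-methylhepta-1,5-dien-2-yl)-13-(phenylsulfonylmethyl)-14-(triisopropylsilyloxy)tetradeca-2,6-diene
Conditions: (NH4)6Mo7O24·4H2O (cat.), 30% H2O2, EtOH, 0 °C → rt
Reagents that add atoms: hydrogen peroxide OO
Why: Molybdate-catalysed peroxide oxidation takes an aryl alkyl sulfide to the sulfone and should leave isolated tri- and 1,1-disubstituted alkenes and both silyl ethers untouched.

Step 16
Reactants: 31 sulfone bis-silyl ether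
Product: 32 (2Z,6E,10S,13S)-3,7-dimethyl-10-(6-methylhepta-1,5-dien-2-yl)-13-(phenylsulfonylmethyl)-14-(triisopropylsilyloxy)tetradeca-2,6-dien-1-ol
Conditions: PPTS, MeOH, rt
Reagents that add atoms: none
Why: Mild acid-catalysed methanolysis removes the primary allylic TBS ether far faster than the bulkier TIPS ether.

Step 17
Reactants: 32 allylic alcohol
Product: 33 (2Z,6E,10S,13S)-1-bromo-3,7-dimethyl-10-(6-methylhepta-1,5-dien-2-yl)-13-(phenylsulfonylmethyl)-14-(triisopropylsilyloxy)tetradeca-2,6-diene
Conditions: CBr4, PPh3, CH2Cl2, −20 °C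
Reagents that add atoms: carbon tetrabromide BrC(Br)(Br)Br
Why: Appel bromination of the Z-allylic alcohol at low temperature should give the neryl-type bromide without allylic transposition or Z/E erosion.

Step 18
Reactants: 33 bromo sulfone
Product: 35 {[(1S,4Z,8E,12S)-5,9-dimethyl-12-(6-methylhepta-1,5-dien-2-yl)-2-(phenylsulfonyl)cyclotetradeca-4,8-dien-1-yl]methoxy}triisopropylsilane (C2 epimers), via α-lithio sulfone 34 (not isolated)
Conditions: LDA, THF, −78 → 0 °C, syringe-pump addition of 33, final 2 mM
Reagents that add atoms: none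
Why: Intramolecular alkylation of an α-sulfonyl carbanion by a primary allylic bromide under high dilution (14-exo-tet closure, a standard cembranoid macrocyclisation) should form the C2–C3 ring bond, SN2′ attack being disfavoured because it would create a quaternary centre in a 12-membered ring.

Step 19
Reactants: 35 macrocyclic sulfone
Product: 36 {[(1S,4Z,8E,12S)-5,9-dimethyl-12-(6-methylhepta-1,5-dien-2-yl)cyclotetradeca-4,8-dien-1-yl]methoxy}triisopropylsilane
Conditions: Na(Hg) (6%), Na2HPO4, MeOH–THF, −20 → 0 °C
Reagents that add atoms: none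
Why: Reductive desulfonylation by electron transfer from sodium amalgam in buffered methanol cleaves the C–S bond of the homoallylic sulfone and protonates the carbanion, removing the activating group without moving any double bond.

Step 20
Reactants: 36 macrocyclic TIPS ether
Product: 37 [(1S,4Z,8E,12S)-5,9-dimethyl-12-(6-methylhepta-1,5-dien-2-yl)cyclotetradeca-4,8-dien-1-yl]methanol
Conditions: TBAF, THF, rt
Reagents that add atoms: none
Why: Fluoride cleavage of the silyl ether releases the primary alcohol and should give the target with both stereocentres and all four alkenes unchanged.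

Compound list

1 | 5-bromo-2-methylpent-2-ene (homoprenyl bromide) | CC(C)=CCCBr | starting material
2 | lithium acetylide–ethylenediamine complex | [Li]C#C.NCCN | starting material
3 | 6-methylhept-5-en-1-yne | C#CCCC=C(C)C | intermediate
4 | 9-[(1Z)-2-bromo-6-methylhepta-1,5-dien-1-yl]-9-borabicyclo[3.3.1]nonane | Br/C(CCC=C(C)C)=C\B1C2CCCC1CCC2 | intermediate
5 | 2-bromo-6-methylhepta-1,5-diene | C=C(Br)CCC=C(C)C | intermediate
6 | nerol | CC(C)=CCC/C(C)=C\CO | starting material
7 | neryl TBS ether | CC(C)=CCC/C(C)=C\CO[Si](C)(C)C(C)(C)C | intermediate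
8 | (2E,6Z)-8-[(tert-butyldimethylsilyl)oxy]-2,6-dimethylocta-2,6-dien-1-ol | OC/C(C)=C/CC/C(C)=C\CO[Si](C)(C)C(C)(C)C | intermediate
9 | {[(2Z,6E)-8-bromo-3,7-dimethylocta-2,6-dien-1-yl]oxy}(tert-butyl)dimethylsilane | BrC/C(C)=C/CC/C(C)=C\CO[Si](C)(C)C(C)(C)C | intermediate
10 | bis(4,4,5,5-tetramethyl-1,3,2-dioxaborolan-2-yl)methane | CC1(C)OB(CB2OC(C)(C)C(C)(C)O2)OC1(C)C | starting material
11 | (pinacolboryl)methylsodium | [Na]CB1OC(C)(C)C(C)(C)O1 | intermediate
12 | homoallylic pinacol boronic ester (C3–C11 piece) | CC1(C)OB(CC/C(C)=C/CC/C(C)=C\CO[Si](C)(C)C(C)(C)C)OC1(C)C | intermediate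
13 | (S)-4-benzyl-1,3-oxazolidin-2-one | O=C1OC[C@H](Cc2ccccc2)N1 | starting material
14 | pent-4-enoyl chloride | C=CCCC(Cl)=O | starting material
15 | (S)-4-benzyl-3-(pent-4-enoyl)-1,3-oxazolidin-2-one | C=CCCC(=O)N1[C@@H](Cc2ccccc2)COC1=O | intermediate
16 | chloromethyl phenyl sulfide | ClCSc1ccccc1 | starting material
17 | trichlorotitanium Z-enolate of 15 | C=CC/C=C(\O[Ti](Cl)(Cl)Cl)N1[C@@H](Cc2ccccc2)COC1=O | intermediate
18 | (4S)-4-benzyl-3-{(2S)-2-[(phenylsulfanyl)methyl]pent-4-enoyl}-1,3-oxazolidin-2-one | C=CC[C@H](CSc1ccccc1)C(=O)N1[C@@H](Cc2ccccc2)COC1=O | intermediate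
19 | (2S)-2-[(phenylsulfanyl)methyl]pent-4-en-1-ol | OC[C@@H](CSc1ccccc1)CC=C | intermediate
20 | triisopropyl{[(2S)-2-[(phenylsulfanyl)methyl]pent-4-en-1-yl]oxy}silane | CC(C)[Si](OC[C@@H](CSc1ccccc1)CC=C)(C(C)C)C(C)C | intermediate
21 | B-alkyl-9-BBN adduct of 20 | CC(C)[Si](OC[C@@H](CSc1ccccc1)CCCB1C2CCCC1CCC2)(C(C)C)C(C)C | intermediate
22 | (4S)-4-[(phenylsulfanyl)methyl]-5-[(triisopropylsilyl)oxy]pentan-1-ol | CC(C)[Si](OC[C@@H](CSc1ccccc1)CCCO)(C(C)C)C(C)C | intermediate
23 | (4S)-4-[(phenylsulfanyl)methyl]-5-[(triisopropylsilyl)oxy]pentyl 2,4,6-triisopropylbenzoate | CC(C)c1cc(C(C)C)c(C(=O)OCCC[C@H](CSc2ccccc2)CO[Si](C(C)C)(C(C)C)C(C)C)c(C(C)C)c1 | intermediate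
24 | (1R)-1-lithio derivative of 23 | [Li][C@@H](OC(=O)c1c(C(C)C)cc(C(C)C)cc1C(C)C)CC[C@H](CSc1ccccc1)CO[Si](C(C)C)(C(C)C)C(C)C | intermediate
25 | lithium boronate complex of 24 and 12 | [Li+].CC1(C)O[B-](CC/C(C)=C/CC/C(C)=C\CO[Si](C)(C)C(C)(C)C)([C@@H](OC(=O)c2c(C(C)C)cc(C(C)C)cc2C(C)C)CC[C@H](CSc2ccccc2)CO[Si](C(C)C)(C(C)C)C(C)C)OC1(C)C | intermediate
26 | (10S,13S) secondary pinacol boronic ester | CC1(C)OB([C@H](CC/C(C)=C/CC/C(C)=C\CO[Si](C)(C)C(C)(C)C)CC[C@H](CSc2ccccc2)CO[Si](C(C)C)(C(C)C)C(C)C)OC1(C)C | intermediate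
27 | (6-methylhepta-1,5-dien-2-yl)lithium | [Li]C(=C)CCC=C(C)C | intermediate
28 | lithium alkenylboronate complex of 26 and 27 | [Li+].CC1(C)O[B-](C(=C)CCC=C(C)C)([C@H](CC/C(C)=C/CC/C(C)=C\CO[Si](C)(C)C(C)(C)C)CC[C@H](CSc2ccccc2)CO[Si](C(C)C)(C(C)C)C(C)C)OC1(C)C | intermediate
29 | β-iodoalkyl boronic ester | CC1(C)OB(C(CI)(CCC=C(C)C)[C@H](CC/C(C)=C/CC/C(C)=C\CO[Si](C)(C)C(C)(C)C)CC[C@H](CSc2ccccc2)CO[Si](C(C)C)(C(C)C)C(C)C)OC1(C)C | intermediate
30 | (2Z,6E,10S,13S) acyclic sulfide carrying the full carbon skeleton | C=C(CCC=C(C)C)[C@H](CC/C(C)=C/CC/C(C)=C\CO[Si](C)(C)C(C)(C)C)CC[C@H](CSc1ccccc1)CO[Si](C(C)C)(C(C)C)C(C)C | intermediate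
31 | corresponding phenyl sulfone | C=C(CCC=C(C)C)[C@H](CC/C(C)=C/CC/C(C)=C\CO[Si](C)(C)C(C)(C)C)CC[C@H](CS(=O)(=O)c1ccccc1)CO[Si](C(C)C)(C(C)C)C(C)C | intermediate
32 | sulfone allylic alcohol | C=C(CCC=C(C)C)[C@H](CC/C(C)=C/CC/C(C)=C\CO)CC[C@H](CS(=O)(=O)c1ccccc1)CO[Si](C(C)C)(C(C)C)C(C)C | intermediate
33 | sulfone allylic bromide | C=C(CCC=C(C)C)[C@H](CC/C(C)=C/CC/C(C)=C\CBr)CC[C@H](CS(=O)(=O)c1ccccc1)CO[Si](C(C)C)(C(C)C)C(C)C | intermediate
34 | α-lithio sulfone of 33 | C=C(CCC=C(C)C)[C@H](CC/C(C)=C/CC/C(C)=C\CBr)CC[C@H](C([Li])S(=O)(=O)c1ccccc1)CO[Si](C(C)C)(C(C)C)C(C)C | intermediate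
35 | macrocyclic C2-sulfone TIPS ether | C=C(CCC=C(C)C)[C@@H]1CC/C(C)=C/CC/C(C)=C\CC(S(=O)(=O)c2ccccc2)[C@H](CO[Si](C(C)C)(C(C)C)C(C)C)CC1 | intermediate
36 | macrocyclic TIPS ether | C=C(CCC=C(C)C)[C@@H]1CC/C(C)=C/CC/C(C)=C\CC[C@H](CO[Si](C(C)C)(C(C)C)C(C)C)CC1 | intermediate
37 | [(1S,4Z,8E,12S)-5,9-dimethyl-12-(6-methylhepta-1,5-dien-2-yl)cyclotetradeca-4,8-dien-1-yl]methanol | C=C(CCC=C(C)C)[C@@H]1CC/C(C)=C/CC/C(C)=C\CC[C@H](CO)CC1 | target

Step count and risks

Total steps: 20. Longest linear sequence: 14 steps (steps 7–20, from 13 and 14).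

Steps most likely to fail:

1. Step 18 (macrocyclisation). Intermolecular alkylation (oligomer formation) and base-induced elimination of the allylic bromide may outrun closure of the 14-membered ring. The fallback sets out from 32. Treatment with n-BuLi (3 equiv) and methyl chloroformate should carbonate the allylic alcohol and carboxylate the sulfone α-carbon in one operation, giving the allylic methyl carbonate α-sulfonyl methyl ester F1. A neutral Tsuji–Trost macrocyclisation (Pd(PPh3)4, dppe, THF, 65 °C, slow addition) should then attack the primary allyl terminus with the soft sulfonyl ester nucleophile and give the macrocyclic α-sulfonyl methyl ester F2. Krapcho demethoxycarbonylation (LiCl, wet DMSO, 120 °C) comes back to the route at 35.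

2. Step 14 (Zweifel coupling). Ate-complex formation between the α-branched vinyllithium and the secondary boronic ester may be incomplete, so that boronic ester is returned or iodine is consumed elsewhere. The fallback sets out from 26. The smaller 1-ethoxyvinyllithium (ethyl vinyl ether, t-BuLi) is used in the same iodine/methoxide sequence to give the 1-ethoxyvinyl coupling product F3, which mild aqueous acid should hydrolyse to the methyl ketone F4. Kinetic enolisation at the methyl group (LDA, −78 °C) and alkylation with prenyl bromide give the homoprenyl ketone F5. Non-basic methylenation (Tebbe reagent) comes back to the route at 30.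

3. Step 13 (lithiation–borylation). Deprotonation of the functionalised benzoate may be slow or incomplete, so that residual s-BuLi meets the boronic ester or the carbenoid is of poor configurational purity when it is trapped. The fallback sets out from 23. The lithiated benzoate is trapped with Me3SnCl to give the isolable (1R)-α-trimethylstannyl benzoate F6, which can be purified and assayed. Tin–lithium exchange with n-BuLi (Et2O, −78 °C, retention) then regenerates 24 cleanly and stoichiometrically before 12 is added, and the sequence comes back to the route at 26.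

Further compounds

F1 | step 18 | allylic methyl carbonate α-sulfonyl methyl ester derived from 32 | C=C(CCC=C(C)C)[C@H](CC/C(C)=C/CC/C(C)=C\COC(=O)OC)CC[C@H](C(C(=O)OC)S(=O)(=O)c1ccccc1)CO[Si](C(C)C)(C(C)C)C(C)C
F2 | step 18 | macrocyclic α-sulfonyl methyl ester | C=C(CCC=C(C)C)[C@@H]1CC/C(C)=C/CC/C(C)=C\CC(C(=O)OC)(S(=O)(=O)c2ccccc2)[C@H](CO[Si](C(C)C)(C(C)C)C(C)C)CC1
F3 | step 14 | 1-ethoxyvinyl coupling product (enol ether) | C=C(OCC)[C@H](CC/C(C)=C/CC/C(C)=C\CO[Si](C)(C)C(C)(C)C)CC[C@H](CSc1ccccc1)CO[Si](C(C)C)(C(C)C)C(C)C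
F4 | step 14 | methyl ketone at C10 | CC(=O)[C@H](CC/C(C)=C/CC/C(C)=C\CO[Si](C)(C)C(C)(C)C)CC[C@H](CSc1ccccc1)CO[Si](C(C)C)(C(C)C)C(C)C
F5 | step 14 | homoprenyl ketone at C10 | CC(C)=CCCC(=O)[C@H](CC/C(C)=C/CC/C(C)=C\CO[Si](C)(C)C(C)(C)C)CC[C@H](CSc1ccccc1)CO[Si](C(C)C)(C(C)C)C(C)C
F6 | step 13 | (1R)-α-trimethylstannyl derivative of 23 | C[Sn](C)(C)[C@@H](OC(=O)c1c(C(C)C)cc(C(C)C)cc1C(C)C)CC[C@H](CSc1ccccc1)CO[Si](C(C)C)(C(C)C)C(C)C
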